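**Retrosynthetic overview**

1. The target is all-trans anhydroeschscholtzxanthin, (3'S)-2,3,4',5'-tetradehydro-4,5'-retro-β,β-caroten-3'-ol (C40H52O). Locants: unprimed = half with the cyclohexatriene-type ring C1–C6; primed = hydroxylated ring C1'–C6'. C3' is the only stereocentre.
2. Key disconnection: the C11–C12 σ-bond, the middle bond of the C10=C11–C12=C13 diene. A C15 (E)-alkenyllithium (C11) adds to a C25 polyenal (C12 = CHO). The resulting 9,12-ene-diol loses two molecules of water vinylogously in the same flask, copying the "anhydro/retro" dehydration by which retro-carotenoids presumably arise.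
3. Enabling feature: the diene sits inside one uninterrupted retro-polyene that runs from ring atom C2 (ring C1–C6) to ring atom C4' (ring C1'–C6'). Formal 1,8-addition of water across C2/C9 and 1,16-addition across C4'/C12 turns it into two ordinary "normal" halves: a 3,4-didehydro-β-ionone-type C15 unit and a zeaxanthin-type C25 apo-aldehyde.
4. C25 half: enzymatic reduction of ketoisophorone sets C3'; enol triflate, Stille coupling to a C15 dienol, Wittig reaction with the C10-dial. C15 half: β-ionone → 3,4-didehydro-β-ionone → ethynyl carbinol → (E)-alkenylstannane.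
5. Rings: both six-membered rings come intact from β-ionone and ketoisophorone; no ring is formed in the route.

Key step: step 11

Assumption: the C6=C7 and C6'=C7' geometry of the target (chain anti to C5 and C5') is taken to be the thermodynamically preferred one, as in all-trans anhydroretinol; the cation-mediated key step is reversible and should deliver it, and a minor 6/6'-cis isomer would be removed by crystallisation of 19 or 20.

**Route**

Step 1
Reactants: 1 β-ionone
Product: 3 dehydro-β-ionone [(E)-4-(2,6,6-trimethylcyclohexa-1,3-dien-1-yl)but-3-en-2-one], via 4-bromo-β-ionone 2 (not isolated)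
Conditions: NBS (1.05 equiv), CCl4, reflux; filter; then PhNEt2, 90 °C
Reagents that add atoms: none
Why: Wohl–Ziegler allylic bromination at ring C4 followed by E2 dehydrobromination should give the conjugated ring 1,3-diene, a sequence long used on β-ionone itself.

Step 2
Reactants: 3 dehydro-β-ionone
Product: 4 rac-(1E)-3-methyl-1-(2,6,6-trimethylcyclohexa-1,3-dien-1-yl)pent-1-en-4-yn-3-ol
Conditions: HC≡CMgBr (1.5 equiv), THF, 0 °C → rt; H2O
Reagents that add atoms: ethynylmagnesium bromide, C#C[Mg]Br
Why: 1,2-addition of an alkynyl Grignard reagent to the dienone carbonyl (classical ethynylation of ionones) should give the tertiary carbinol; its racemic centre (C9) is erased in step 11.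

Step 3
Reactants: 4 ethynyl carbinol
Product: 5 rac-(1E,4E)-3-methyl-1-(tributylstannyl)-5-(2,6,6-trimethylcyclohexa-1,3-dien-1-yl)penta-1,4-dien-3-ol
Conditions: Bu3SnH (1.2 equiv), PdCl2(PPh3)2 (2 mol %), THF, 0 °C → rt
Reagents that add atoms: tributyltin hydride, CCCC[SnH](CCCC)CCCC
Why: Pd-catalysed syn-hydrostannation of the terminal alkyne should place tin at the terminal carbon, away from the bulky tertiary carbinol, and fix the (E)-C10=C11 geometry, leaving the conjugated alkenes untouched.

Step 4
Reactants: 6 ketoisophorone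
Product: 8 (4R,6R)-actinol [(4R,6R)-4-hydroxy-2,2,6-trimethylcyclohexan-1-one], via (6R)-levodione 7 (not isolated)
Conditions: ene-reductase (Old Yellow Enzyme class); after full conversion carbonyl reductase (levodione reductase type); NAD(P)+ (cat.), glucose, glucose dehydrogenase, phosphate buffer pH 7.0, 30 °C
Reagents that add atoms: none
Why: biocatalytic ene-reduction of the enone C=C followed by regio- and face-selective ketoreduction of the unhindered C4 carbonyl should set the (4R)-carbinol, the future C3', under enzyme control; the C6 centre is removed in step 6.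

Step 5
Reactants: 8 (4R,6R)-actinol
Product: 9 (4R,6R)-4-[(tert-butyldiphenylsilyl)oxy]-2,2,6-trimethylcyclohexan-1-one
Conditions: TBDPSCl (1.2 equiv), imidazole, DMF, rt
Reagents that add atoms: tert-butyl(chloro)diphenylsilane, CC(C)(C)[Si](Cl)(c1ccccc1)c1ccccc1
Why: standard silylation of a secondary alcohol; the acid-resistant TBDPS group is chosen to survive steps 9 and 11.

Step 6
Reactants: 9 silyl ether
Product: 10 (4R)-4-[(tert-butyldiphenylsilyl)oxy]-2,6,6-trimethylcyclohex-1-en-1-yl trifluoromethanesulfonate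
Conditions: LDA (1.2 equiv), THF, −78 → 0 °C; PhNTf2 (1.2 equiv), −78 °C → rt
Reagents that add atoms: N-phenylbis(trifluoromethanesulfonimide), O=S(=O)(N(c1ccccc1)S(=O)(=O)C(F)(F)F)C(F)(F)F
Why: the ketone has a single enolisable position (C6–H; C2 is quaternary), so enolate O-triflation should give one tetrasubstituted enol triflate, as known for 2,2,6-trimethylcyclohexanone.

Step 7
Reactants: 11 (2E)-3-methylpent-2-en-4-yn-1-ol
Product: 12 (2E,4E)-3-methyl-5-(tributylstannyl)penta-2,4-dien-1-ol
Conditions: Bu3SnH (1.1 equiv), PdCl2(PPh3)2 (2 mol %), THF, 0 °C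
Reagents that add atoms: tributyltin hydride, CCCC[SnH](CCCC)CCCC
Why: Pd-catalysed syn-hydrostannation of the terminal enyne should give the (E)-β-stannyl dienol; any internal regioisomer would be removed by chromatography.

Step 8
Reactants: 10 enol triflate; 12 dienylstannane
Product: 13 (2E,4E)-5-[(4R)-4-[(tert-butyldiphenylsilyl)oxy]-2,6,6-trimethylcyclohex-1-en-1-yl]-3-methylpenta-2,4-dien-1-ol
Conditions: Pd2(dba)3 (2.5 mol %), AsPh3 (20 mol %), NMP, 60 °C
Reagents that add atoms: none
Why: Stille coupling with a weakly donating arsine ligand in a polar solvent should join the hindered cyclohexenyl triflate to the alkenylstannane with retention of geometry, as precedented for 2,6,6-trimethylcyclohexenyl triflates in retinoid synthesis.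

Step 9
Reactants: 13 C15 dienol
Product: 14 [(2E,4E)-5-[(4R)-4-[(tert-butyldiphenylsilyl)oxy]-2,6,6-trimethylcyclohex-1-en-1-yl]-3-methylpenta-2,4-dien-1-yl]triphenylphosphonium bromide
Conditions: PPh3·HBr (1.05 equiv), CH2Cl2, 0 °C → rt
Reagents that add atoms: triphenylphosphine hydrobromide, [Br-].[PH+](c1ccccc1)(c1ccccc1)c1ccccc1
Why: acid-mediated ionisation of the primary dienylic alcohol and capture of the pentadienyl cation by PPh3 at the unhindered terminus is the classical C15 Wittig-salt formation; the remote secondary TBDPS ether should survive the buffered HBr.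

Step 10
Reactants: 14 phosphonium salt; 15 C10-dial [(2E,4E,6E)-2,7-dimethylocta-2,4,6-trienedial]
Product: 16 (2E,4E,6E,8E,10E,12E)-13-[(4R)-4-[(tert-butyldiphenylsilyl)oxy]-2,6,6-trimethylcyclohex-1-en-1-yl]-2,7,11-trimethyltrideca-2,4,6,8,10,12-hexaenal
Conditions: NaOMe (1.1 equiv), CH2Cl2–MeOH, 0 °C → rt, 14 added slowly to 15 (3 equiv); then I2 (cat.), CH2Cl2, rt
Reagents that add atoms: none
Why: Wittig olefination of the semistabilised allylic ylide with one formyl group of the dial (excess dial favours mono-olefination) followed by iodine-catalysed Z→E equilibration is the standard assembly of apo-12'-carotenals.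

Step 11
Reactants: 5 C15 alkenylstannane; 16 C25 polyenal
Product: 19 3'-O-TBDPS ether of the target, via dilithiated alkenyl alkoxide 17 (not isolated), via ene-diol 18 (not isolated)
Conditions: 5 (1.4 equiv), n-BuLi (2.8 equiv), THF, −78 → −40 °C; 16, −78 °C; then HCl (2 M in Et2O, ca. 6 equiv), −78 → −30 °C; aq. NaHCO3 (Ar, dark)
Reagents that add atoms: none
Why: Tin–lithium exchange converts 5 into the (E)-alkenyllithium 17, whose hard 1,2-addition to the formyl carbon C12 of 16 creates the C11–C12 σ-bond and the (10E)-9,12-ene-diol 18 (as its dilithium alkoxide). Acidification ionises the two doubly allylic carbinols to delocalised polyenyl cations, each discharged by proton loss from the remote ring methylene (C4'–H from the C12 cation, C2–H from the C9 cation), so that two vinylogous E1 dehydrations (formally 1,16 and 1,8) move every double bond by one position and build the complete retro-chromophore C2=C3 to C5'=C4'. The closest known reaction types are the 1,2-addition of alkenyl- and alkynyl-metals to apocarotenals and the acid-induced "anhydro" (retro) dehydration of retinol, of its 3,4-didehydro congener and of allylic carotenols, which this step copies as the presumed natural origin of the retro system. No ring is closed and no stereocentre is created: the carbinol centres C9 and C12 of 18 (diastereomer mixture) become sp2, and C3' is not ionised before the retro system exists, so its configuration is carried over unchanged (the descriptor changes from R to S only because C4' becomes sp2). The selectivity needed is 1,2- over conjugate addition (alkenyllithium at −78 °C), ionisation of the free bis-allylic carbinols in preference to the bulky, weakly basic 3'-silyl ether (low temperature, short contact, prompt neutralisation), trans C10=C11 geometry (fixed by the syn-hydrostannation of step 3, which also rules out closure to a 2,5-dihydrofuran), and proton loss at C2/C4' and not at methyl groups, which reversible protonation should correct towards the fully conjugated all-trans isomer.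

Step 12
Reactants: 19 silyl ether
Product: 20 target, (3'S)-2,3,4',5'-tetradehydro-4,5'-retro-β,β-caroten-3'-ol
Conditions: TBAF (3 equiv), AcOH (3 equiv), THF, rt, dark, Ar; chromatography on deactivated silica; crystallisation
Reagents that add atoms: none
Why: buffered fluoride-mediated desilylation cleaves only the Si–O bond, so the allylic carbinol, its configuration and the acid-sensitive polyene should be preserved.

**Compound list**

1 | β-ionone, (E)-4-(2,6,6-trimethylcyclohex-1-en-1-yl)but-3-en-2-one | CC(=O)/C=C/C1=C(C)CCCC1(C)C | starting material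
2 | 4-bromo-β-ionone, rac-(E)-4-(3-bromo-2,6,6-trimethylcyclohex-1-en-1-yl)but-3-en-2-one (formed in the flask) | CC(=O)/C=C/C1=C(C)C(Br)CCC1(C)C | intermediate
3 | 3,4-didehydro-β-ionone, (E)-4-(2,6,6-trimethylcyclohexa-1,3-dien-1-yl)but-3-en-2-one | CC(=O)/C=C/C1=C(C)C=CCC1(C)C | intermediate
4 | rac-(1E)-3-methyl-1-(2,6,6-trimethylcyclohexa-1,3-dien-1-yl)pent-1-en-4-yn-3-ol | C#CC(C)(O)/C=C/C1=C(C)C=CCC1(C)C | intermediate
5 | rac-(1E,4E)-3-methyl-1-(tributylstannyl)-5-(2,6,6-trimethylcyclohexa-1,3-dien-1-yl)penta-1,4-dien-3-ol | CCCC[Sn](CCCC)(CCCC)/C=C/C(C)(O)/C=C/C1=C(C)C=CCC1(C)C | intermediate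
6 | ketoisophorone, 2,6,6-trimethylcyclohex-2-ene-1,4-dione | CC1=CC(=O)CC(C)(C)C1=O | starting material
7 | (6R)-levodione, (6R)-2,2,6-trimethylcyclohexane-1,4-dione (formed in the flask) | O=C1[C@H](C)CC(=O)CC1(C)C | intermediate
8 | (4R,6R)-actinol, (4R,6R)-4-hydroxy-2,2,6-trimethylcyclohexan-1-one | O=C1[C@H](C)C[C@@H](O)CC1(C)C | intermediate
9 | (4R,6R)-4-[(tert-butyldiphenylsilyl)oxy]-2,2,6-trimethylcyclohexan-1-one | O=C1[C@H](C)C[C@@H](O[Si](c2ccccc2)(c2ccccc2)C(C)(C)C)CC1(C)C | intermediate
10 | (4R)-4-[(tert-butyldiphenylsilyl)oxy]-2,6,6-trimethylcyclohex-1-en-1-yl trifluoromethanesulfonate | O=S(=O)(OC1=C(C)C[C@@H](O[Si](c2ccccc2)(c2ccccc2)C(C)(C)C)CC1(C)C)C(F)(F)F | intermediate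
11 | (2E)-3-methylpent-2-en-4-yn-1-ol | C#C/C(C)=C/CO | starting material
12 | (2E,4E)-3-methyl-5-(tributylstannyl)penta-2,4-dien-1-ol | CCCC[Sn](CCCC)(CCCC)/C=C/C(C)=C/CO | intermediate
13 | (2E,4E)-5-[(4R)-4-[(tert-butyldiphenylsilyl)oxy]-2,6,6-trimethylcyclohex-1-en-1-yl]-3-methylpenta-2,4-dien-1-ol | OC/C=C(C)/C=C/C1=C(C)C[C@@H](O[Si](c2ccccc2)(c2ccccc2)C(C)(C)C)CC1(C)C | intermediate
14 | [(2E,4E)-5-[(4R)-4-[(tert-butyldiphenylsilyl)oxy]-2,6,6-trimethylcyclohex-1-en-1-yl]-3-methylpenta-2,4-dien-1-yl]triphenylphosphonium bromide | [Br-].c1ccccc1[P+](c1ccccc1)(c1ccccc1)C/C=C(C)/C=C/C1=C(C)C[C@@H](O[Si](c2ccccc2)(c2ccccc2)C(C)(C)C)CC1(C)C | intermediate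
15 | C10-dial, (2E,4E,6E)-2,7-dimethylocta-2,4,6-trienedial | O=C/C(C)=C/C=C/C=C(C)/C=O | starting material
16 | (2E,4E,6E,8E,10E,12E)-13-[(4R)-4-[(tert-butyldiphenylsilyl)oxy]-2,6,6-trimethylcyclohex-1-en-1-yl]-2,7,11-trimethyltrideca-2,4,6,8,10,12-hexaenal (formyl carbon = C12 of the target) | O=C/C(C)=C/C=C/C=C(C)/C=C/C=C(C)/C=C/C1=C(C)C[C@@H](O[Si](c2ccccc2)(c2ccccc2)C(C)(C)C)CC1(C)C | intermediate
17 | lithium (1E,4E)-1-lithio-3-methyl-5-(2,6,6-trimethylcyclohexa-1,3-dien-1-yl)penta-1,4-dien-3-olate (formed in the flask) | [Li]/C=C/C(C)(O[Li])/C=C/C1=C(C)C=CCC1(C)C | intermediate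
18 | C40 (10E)-ene-9,12-diol: 3,4-didehydro-β-ring–CH=CH–C(CH3)(OH)–CH=CH–CH(OH)–all-E heptaene chain–(3'R)-3'-TBDPSO-β-ring, mixture of C9/C12 diastereomers (formed in the flask as the dilithium alkoxide) | CC1=C(/C=C/C(C)(O)/C=C/C(O)/C(C)=C/C=C/C=C(C)/C=C/C=C(C)/C=C/C2=C(C)C[C@@H](O[Si](c3ccccc3)(c3ccccc3)C(C)(C)C)CC2(C)C)C(C)(C)CC=C1 | intermediate
19 | (3'S)-3'-[(tert-butyldiphenylsilyl)oxy]-2,3,4',5'-tetradehydro-4,5'-retro-β,β-carotene, all-trans | CC1=CC=CC(C)(C)\C1=C/C=C(C)/C=C/C=C(C)/C=C/C=C/C(C)=C/C=C/C(C)=C/C=C1/C(C)=C[C@@H](O[Si](c2ccccc2)(c2ccccc2)C(C)(C)C)CC1(C)C | intermediate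
20 | (3'S)-2,3,4',5'-tetradehydro-4,5'-retro-β,β-caroten-3'-ol (anhydroeschscholtzxanthin), all-trans | CC1=CC=CC(C)(C)\C1=C/C=C(C)/C=C/C=C(C)/C=C/C=C/C(C)=C/C=C/C(C)=C/C=C1/C(C)=C[C@@H](O)CC1(C)C | target

**Step count and risks**

Total step count: 12. Longest linear sequence: 8 steps (4, 5, 6, 8, 9, 10, 11, 12, from ketoisophorone).

Steps most likely to fail:

Step 11. Several processes may go wrong. Ionisation may not stop at the two carbinols, because the 3'-silyloxy group becomes allylic once the retro system exists and may be lost as well. Proton loss may take the wrong direction: enolisation at the C12 carbinol carbon if C9 ionises first, or loss from methyl groups. The C6=C7 and C6'=C7' bonds may form as geometric mixtures. The fallback is the classical acetylenic carbinol route, with each stage isolated; it sets out from 4 and 16 and comes back at 19. The dilithio derivative of 4 (n-BuLi, 2 equiv, THF, −78 °C) would be added to 16 to give, after neutral work-up, the ynediol F1, which is purified. Its dehydration (aqueous HBr, CH2Cl2, −15 °C) has no alkene between the carbinols to relay charge, and should give the 10,11-didehydro retro-polyene F2. Semi-hydrogenation over Lindlar catalyst should give the (10Z)-polyene F3, and thermal or iodine-catalysed Z→E isomerisation should then lead to 19.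

Step 8. Oxidative addition and transmetalation at the tetrasubstituted, doubly flanked enol triflate may be too slow, so that protodestannylation and homocoupling of the stannane take over. The fallback builds the side chain by carbonyl addition; it sets out from 9 and 11 and comes back at 13. The dilithio derivative of 11 (n-BuLi, 2 equiv) would add to ketone 9 to give the propargylic diol F4. Selective acetylation of the primary hydroxyl (Ac2O, pyridine, 0 °C) gives the monoacetate F5. Dehydration of the tertiary alcohol (POCl3, pyridine), which can only proceed towards C6, gives the enyne acetate F6. LiAlH4 in THF then removes the acetate and, through the allylic alkoxide, trans-hydroaluminates the triple bond to give the (2E,4E)-dienol 13.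

Step 10. A second olefination of the symmetrical dial and incomplete equilibration of the new double bond may erode the mono-aldehyde. The fallback desymmetrises the dial first; it sets out from 15 and 14 and comes back at 16. Dial 15 would be converted with neopentyl glycol (1 equiv, PPTS cat.; unreacted dial recycled) into the mono-acetal F7. A Wittig reaction of 14 with F7 (NaOMe, CH2Cl2–MeOH) gives the C25 acetal F8. Mild hydrolysis (PPTS, acetone–water), which the TBDPS ether tolerates, then releases 16.

**Further compounds**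

F1 | step 11 | C40 10-yne-9,12-diol: 3,4-didehydro-β-ring–CH=CH–C(CH3)(OH)–C≡C–CH(OH)–all-E heptaene chain–(3'R)-3'-TBDPSO-β-ring (diastereomer mixture) | CC1=C(/C=C/C(C)(O)C#CC(O)/C(C)=C/C=C/C=C(C)/C=C/C=C(C)/C=C/C2=C(C)C[C@@H](O[Si](c3ccccc3)(c3ccccc3)C(C)(C)C)CC2(C)C)C(C)(C)CC=C1
F2 | step 11 | 10,11-didehydro derivative of 19 | CC1=CC=CC(C)(C)\C1=C/C=C(C)/C#C/C=C(C)/C=C/C=C/C(C)=C/C=C/C(C)=C/C=C1/C(C)=C[C@@H](O[Si](c2ccccc2)(c2ccccc2)C(C)(C)C)CC1(C)C
F3 | step 11 | (10Z)-isomer of 19 | CC1=CC=CC(C)(C)/C1=C\C=C(C)\C=C/C=C(C)/C=C/C=C/C(C)=C/C=C/C(C)=C/C=C1/C(C)=C[C@@H](O[Si](c2ccccc2)(c2ccccc2)C(C)(C)C)CC1(C)C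
F4 | step 8 | (4R,6R)-4-[(tert-butyldiphenylsilyl)oxy]-1-[(3E)-5-hydroxy-3-methylpent-3-en-1-yn-1-yl]-2,2,6-trimethylcyclohexan-1-ol (C1 epimers) | OC/C=C(C)/C#CC1(O)[C@H](C)C[C@@H](O[Si](c2ccccc2)(c2ccccc2)C(C)(C)C)CC1(C)C
F5 | step 8 | (2E)-5-[(4R,6R)-4-[(tert-butyldiphenylsilyl)oxy]-1-hydroxy-2,2,6-trimethylcyclohexyl]-3-methylpent-2-en-4-yn-1-yl acetate | CC(=O)OC/C=C(C)/C#CC1(O)[C@H](C)C[C@@H](O[Si](c2ccccc2)(c2ccccc2)C(C)(C)C)CC1(C)C
F6 | step 8 | (2E)-5-[(4R)-4-[(tert-butyldiphenylsilyl)oxy]-2,6,6-trimethylcyclohex-1-en-1-yl]-3-methylpent-2-en-4-yn-1-yl acetate | CC(=O)OC/C=C(C)/C#CC1=C(C)C[C@@H](O[Si](c2ccccc2)(c2ccccc2)C(C)(C)C)CC1(C)C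
F7 | step 10 | (2E,4E,6E)-7-(5,5-dimethyl-1,3-dioxan-2-yl)-2-methylocta-2,4,6-trienal | O=C/C(C)=C/C=C/C=C(C)/C1OCC(C)(C)CO1
F8 | step 10 | neopentyl glycol acetal of 16 | C1(OCC(C)(C)CO1)/C(C)=C/C=C/C=C(C)/C=C/C=C(C)/C=C/C2=C(C)C[C@@H](O[Si](c3ccccc3)(c3ccccc3)C(C)(C)C)CC2(C)C
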